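You asked for a quick number, with the hunch that the yield follows the starting material; we have decided to reckon from the crystals instead.

starting material 0.50 M; gas phase 98 mM (held); time 80 min

    dissolved gas + target → over-reacted product (k1 = 0.0291 M⁻¹ s⁻¹)
    crystals ⇌ target, rate k2*(cs2 - [target]) while solid is left; crystals form when [target] > cs2 (cs2 = 11 mM, k2 = 0.0112 s⁻¹)
    gas phase ⇌ dissolved gas, rate k3*(csat - [dissolved gas]) (k3 = 0.0721 s⁻¹, csat = 98 mM)
    starting material + dissolved gas → target (k4 = 0.0143 M⁻¹ s⁻¹)
    starting material + target → side product (k5 = 5.50 × 10⁻⁴ M⁻¹ s⁻¹)
    dissolved gas → decomposed reagent (k6 = 2.22 × 10⁻⁴ s⁻¹)

1. target and crystals together at 80 min, in percent of the starting material charged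
2. concentration of dissolved gas in solution at 80 min, in percent of saturation

- percentages count the starting material that a species holds: one side product counts as two
- target is meant together with its crystals
- solid, in amounts per volume of the solution: crystals
- at the start none of the gas is dissolved
- run time (flask): 80 min

Gas enters the solution with a coefficient of 0.0721 s⁻¹, faster than the charged starting material takes it up, at 0.00715 s⁻¹, so we take the dissolved gas as saturated, at 98 mM. Starting material then falls with a time constant of 11.9 min, shorter than the run, so we count it as converted.

At that gas level, dissolved target over-reacts with a pseudo-first-order constant of 0.00285 s⁻¹, while it joins the crystals with 0.0112 s⁻¹, which is faster. Of the target as it forms, we therefore expect a share of 20.3% to over-react before it reaches a crystal.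

Once target has stopped forming and crystals still stand, their dissolving balances over-reaction with dissolved target at 8.77 mM, below the solubility of 11 mM. The same balance, written while target still forms, gives that share on top of a steady amount per minute, the over-reaction constant times that concentration; we call this the leak, 1.50 mM min⁻¹. We count it over the whole 80 min, so we reckon that it takes 0.120 M from the 0.50 M charged.

We leave out the side product, whose constant is smaller than that of the step forming target. Our number for target and crystals is then 55.7%. Weighing gas transfer against the gas lost to decomposition and to dissolved target puts the saturation at the end of the run at 99.3%.

The forecast gave 55.3% and 99.3%, on the ground that “Gas transfer is fast”. The simulated flask gives 55.5% and 99.3%.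

Take the neighbouring flask, the same but charged with 0.12 M of starting material. The share of over-reaction leaves it 0.0956 M as target and crystals together, and we reckon that the leak empties this in 63.8 min, shorter than the run of 80 min. At 80.0 min that flask holds crystals at 0% and target at 0.330%, with over-reacted product at 98.5%.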